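**Numbering used below:** drimane numbering for the decalin (C1–C10, C8=CH2, C11 = side-chain CH2, C12 = side-chain C=O); primes for the cyclopentenone (C1′ = ring C=O, C4′ = carbinol).

**Assumption:** 2 (predominantly E), Grignard 6, 8 and silyl ether 12 are bought as such; one-pot two-stage operations (Steps 6 and 8) are counted as single steps.

## Retrosynthetic overview

1. C2′–CH2–S bond: made last by a three-component α-thiomethylation of the cyclopentenone with CH2O and methyl (R)-3-mercaptolactate.
2. α-Ketol/enone: C12 is a 1,3-dithiane linchpin; the C4′ carbinol comes from anti 1,2-addition of the lithiated dithiane to (S)-4-silyloxycyclopentenone, followed by allylic oxidation and dithiane hydrolysis.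
3. Key step: Ti(III) radical bicyclization of the fully assembled (S)-epoxy-diene, forming C4–C5 then C9–C10 and the C8=CH2 alkene in one operation.
4. Epoxy-polyene: chloro-ketal Claisen (C1–C2 bond, E-alkene), then CBS reduction and ring closure; the allylic alcohol comes from an aldehyde made by two SN2 alkylations of (E)-1,4-dibromo-2-methylbut-2-ene.
5. Ring order: cyclopentene ring (purchased) → ring A → ring B (A and B in the same step).

## Route

**Step 1**
Reactants: 1 (1,3-dithiane); 2 ((E)-1,4-dibromo-2-methylbut-2-ene)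
Product: 3, 2-[(2E)-4-bromo-3-methylbut-2-en-1-yl]-1,3-dithiane
Conditions: 1, n-BuLi, THF, −30 °C; then add to 2 (2.5 equiv), THF, −78 °C
Reagents that add atoms: none
Why: Corey–Seebach SN2 alkylation at the more reactive, prenyl-type CH2Br (the one on the CH= carbon); excess dibromide suppresses bis-alkylation and the E geometry of 2 is carried through.

**Step 2**
Reactants: 3; 4 (acetaldehyde N,N-dimethylhydrazone)
Product: 5, (4E)-6-(1,3-dithian-2-yl)-4-methylhex-4-enal
Conditions: 4, LDA, THF, 0 °C; then 3, −78 → 0 °C; then sat. aq. oxalic acid/Et2O, rt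
Reagents that add atoms: water, O (aldehyde oxygen on hydrolysis)
Why: Stork/Corey–Enders aza-enolate alkylation of the remaining primary allylic bromide gives the C6–C7 bond, and mild biphasic acid frees the aldehyde without touching the dithiane.

**Step 3**
Reactants: 5; 6 (isopropenylmagnesium bromide)
Product: 7, (6E)-8-(1,3-dithian-2-yl)-2,6-dimethylocta-1,6-dien-3-ol (racemic carbinol)
Conditions: THF, −78 → 0 °C
Reagents that add atoms: none
Why: Grignard 1,2-addition to the aldehyde; the new carbinol centre is racemic but is destroyed in Step 5.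

**Step 4**
Reactants: 8 (3-chloro-3-methylbutan-2-one)
Product: 9, 3-chloro-2,2-dimethoxy-3-methylbutane
Conditions: HC(OMe)3, MeOH, TsOH (cat.), rt
Reagents that add atoms: trimethyl orthoformate, COC(OC)OC; methanol, CO
Why: Acid-catalysed ketalization driven by the orthoformate gives Johnson's chloro ketal.

**Step 5**
Reactants: 7; 9 (3 equiv)
Product: 10, (6E,10E)-2-chloro-12-(1,3-dithian-2-yl)-2,6,10-trimethyldodeca-6,10-dien-3-one
Conditions: 2,4-dinitrophenol (cat.), toluene, 110 °C (MeOH distilled off)
Reagents that add atoms: none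
Why: Johnson chloro-ketal Claisen rearrangement: ketal exchange and MeOH loss give the allyl enol ether, and the chair [3,3] transition state with the chain equatorial gives the (E)-trisubstituted C5=C10 alkene while forming C1–C2.

**Step 6**
Reactants: 10
Product: 11, 2-{(2E,6E)-9-[(2S)-3,3-dimethyloxiran-2-yl]-3,7-dimethylnona-2,6-dien-1-yl}-1,3-dithiane
Conditions: (R)-Me-CBS (20 mol%), catecholborane, toluene, −78 °C; then K2CO3, MeOH, rt
Reagents that add atoms: none
Why: CBS reduction with CClMe2 as the large group gives the (S)-chlorohydrin (catecholborane at −78 °C leaves the alkenes alone), and the alkoxide then displaces the tertiary chloride with retention at the carbinol carbon to give the (S)-epoxide (C3).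

**Step 7**
Reactants: 11; 12 ((4S)-4-[(tert-butyldimethylsilyl)oxy]cyclopent-2-en-1-one)
Product: 13, (1R,4S)-4-[(tert-butyldimethylsilyl)oxy]-1-(2-{(2E,6E)-9-[(2S)-3,3-dimethyloxiran-2-yl]-3,7-dimethylnona-2,6-dien-1-yl}-1,3-dithian-2-yl)cyclopent-2-en-1-ol (OH cis to OTBS)
Conditions: 11, n-BuLi, THF, −30 °C; then 12, −78 °C
Reagents that add atoms: none
Why: Corey–Seebach 1,2-addition of the 2-alkyl-2-lithiodithiane to the enone carbonyl (no HMPA, so 1,2 over 1,4), anti to the OTBS group, sets the quaternary carbinol C4′ as (R).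

**Step 8 (key step)**
Reactants: 13
Product: 14, (1R,4S)-1-(2-{[(1S,4aR,6S,8aR)-6-hydroxy-5,5,8a-trimethyl-2-methylidenedecahydronaphthalen-1-yl]methyl}-1,3-dithian-2-yl)cyclopent-2-ene-1,4-diol
Conditions: Cp2TiCl2 (30 mol%), Mn, TMSCl, 2,4,6-collidine, THF, rt (slow addition of 13); then TBAF, THF
Reagents that add atoms: none
Why: Nugent–RajanBabu Ti(III) epoxy-polyene radical cyclization: Cp2TiCl opens the epoxide homolytically to the tertiary C4 radical, which closes 6-endo onto C5=C10 and then 6-endo onto C9=C8 through a chair–chair array (so the (S)-epoxide fixes 3β-OH, 5α-H, 10β-Me, 9α-H), and the tertiary C8 radical is terminated by Ti(III) H-abstraction from the methyl to give the exocyclic alkene; TBAF then removes the TMS and TBS groups.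

**Step 9**
Reactants: 14
Product: 15, (4R)-4-hydroxy-4-(2-{[(1S,4aR,6S,8aR)-6-hydroxy-5,5,8a-trimethyl-2-methylidenedecahydronaphthalen-1-yl]methyl}-1,3-dithian-2-yl)cyclopent-2-en-1-one
Conditions: MnO2, CH2Cl2, rt
Reagents that add atoms: none
Why: MnO2 oxidizes only the allylic secondary alcohol; the non-allylic 3-OH and the tertiary OH are untouched, and the C1′ stereocentre that relayed chirality to C4′ is erased.

**Step 10**
Reactants: 15
Product: 16, (4R)-4-hydroxy-4-{2-[(1S,4aR,6S,8aR)-6-hydroxy-5,5,8a-trimethyl-2-methylidenedecahydronaphthalen-1-yl]acetyl}cyclopent-2-en-1-one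
Conditions: PhI(OCOCF3)2, NaHCO3, MeCN/H2O, 0 °C
Reagents that add atoms: water, O (ketone oxygen)
Why: Hypervalent-iodine dethioacetalization unmasks the C12 ketone much faster than it attacks the isolated alkene; C11 is now flanked by sp3 C9, so the ketone cannot conjugate.

**Step 11**
Reactants: 17 (methyl (2S)-oxirane-2-carboxylate)
Product: 18, methyl (2R)-2-hydroxy-3-sulfanylpropanoate
Conditions: (Me3Si)2S, TBAF (cat.), THF, 0 °C → rt; aq. NH4Cl
Reagents that add atoms: hexamethyldisilathiane, C[Si](C)(C)S[Si](C)(C)C (S)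
Why: Fluoride-activated silylthiolate opens the glycidate at the terminal CH2, so C2 is untouched; the descriptor changes from S to R only because the CIP priorities change.

**Step 12**
Reactants: 16; 18 (1.3 equiv); 19 (formaldehyde, 37% aq.)
Product: 20, Alternarin A
Conditions: Et3N, MeOH, 45 °C
Reagents that add atoms: none
Why: Kirk–Petrow-type three-component α-thiomethylation (thia-Michael addition, aldol with CH2O, dehydration, then SN2′ thiol exchange that restores the endocyclic enone) places CH2–SR on the enone α-carbon C2′; no stereocentre is formed or disturbed.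

## Compound list

1 | 1,3-dithiane | C1CSCSC1 | starting material
2 | (E)-1,4-dibromo-2-methylbut-2-ene | BrC/C(C)=C/CBr | starting material
3 | 2-[(2E)-4-bromo-3-methylbut-2-en-1-yl]-1,3-dithiane | BrC/C(C)=C/CC1SCCCS1 | intermediate
4 | acetaldehyde N,N-dimethylhydrazone | CC=NN(C)C | starting material
5 | (4E)-6-(1,3-dithian-2-yl)-4-methylhex-4-enal | O=CCC/C(C)=C/CC1SCCCS1 | intermediate
6 | isopropenylmagnesium bromide | C=C(C)[Mg]Br | starting material
7 | (6E)-8-(1,3-dithian-2-yl)-2,6-dimethylocta-1,6-dien-3-ol (racemic) | C=C(C)C(O)CC/C(C)=C/CC1SCCCS1 | intermediate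
8 | 3-chloro-3-methylbutan-2-one | CC(=O)C(C)(C)Cl | starting material
9 | 3-chloro-2,2-dimethoxy-3-methylbutane | COC(C)(OC)C(C)(C)Cl | intermediate
10 | (6E,10E)-2-chloro-12-(1,3-dithian-2-yl)-2,6,10-trimethyldodeca-6,10-dien-3-one | CC(C)(Cl)C(=O)CC/C(C)=C/CC/C(C)=C/CC1SCCCS1 | intermediate
11 | 2-{(2E,6E)-9-[(2S)-3,3-dimethyloxiran-2-yl]-3,7-dimethylnona-2,6-dien-1-yl}-1,3-dithiane | CC1(C)O[C@H]1CC/C(C)=C/CC/C(C)=C/CC1SCCCS1 | intermediate
12 | (4S)-4-[(tert-butyldimethylsilyl)oxy]cyclopent-2-en-1-one | O=C1C=C[C@@H](O[Si](C)(C)C(C)(C)C)C1 | starting material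
13 | (1R,4S)-4-(TBSO)-1-[2-((S)-10,11-epoxyfarnesyl)-1,3-dithian-2-yl]cyclopent-2-en-1-ol (full name in Step 7) | CC1(C)O[C@H]1CC/C(C)=C/CC/C(C)=C/CC1(SCCCS1)[C@]1(O)C=C[C@@H](O[Si](C)(C)C(C)(C)C)C1 | intermediate
14 | bicyclic dithiane triol (3β-OH, 5α-H, 9α-H, 10β-Me; cis-cyclopentene-1,4-diol; full name in Step 8) | C=C1CC[C@H]2C(C)(C)[C@@H](O)CC[C@]2(C)[C@H]1CC1(SCCCS1)[C@]1(O)C=C[C@@H](O)C1 | intermediate
15 | (4R)-4-hydroxy-4-(dithianyl) cyclopentenone (full name in Step 9) | C=C1CC[C@H]2C(C)(C)[C@@H](O)CC[C@]2(C)[C@H]1CC1(SCCCS1)[C@]1(O)C=CC(=O)C1 | intermediate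
16 | (4R)-4-hydroxy-4-{2-[(1S,4aR,6S,8aR)-6-hydroxy-5,5,8a-trimethyl-2-methylidenedecahydronaphthalen-1-yl]acetyl}cyclopent-2-en-1-one | C=C1CC[C@H]2C(C)(C)[C@@H](O)CC[C@]2(C)[C@H]1CC(=O)[C@]1(O)C=CC(=O)C1 | intermediate
17 | methyl (2S)-oxirane-2-carboxylate | COC(=O)[C@@H]1CO1 | starting material
18 | methyl (2R)-2-hydroxy-3-sulfanylpropanoate | COC(=O)[C@@H](O)CS | intermediate
19 | formaldehyde | C=O | starting material
20 | Alternarin A: methyl (2R)-2-hydroxy-3-{[((3R)-3-hydroxy-3-{2-[(1S,4aR,6S,8aR)-6-hydroxy-5,5,8a-trimethyl-2-methylidenedecahydronaphthalen-1-yl]acetyl}-5-oxocyclopent-1-en-1-yl)methyl]sulfanyl}propanoate | C=C1CC[C@H]2C(C)(C)[C@@H](O)CC[C@]2(C)[C@H]1CC(=O)[C@]1(O)C=C(CSC[C@H](O)C(=O)OC)C(=O)C1 | target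

## Step count

- Total steps: 12 (14 if the second stages of Steps 6 and 8 are counted separately).
- Longest linear sequence: 10 (Steps 1, 2, 3, 5, 6, 7, 8, 9, 10, 12).

## Steps most likely to fail, with fallbacks

1. **Step 8 (Ti(III) bicyclization on the full skeleton).** The C8 radical could add 6-exo to the cyclopentene, the cascade could stop at the monocycle, or endo-alkene isomers could form. Fallback: cyclize 11 itself, which is a simple epoxyfarnesyl-type substrate, to the bicyclic dithiane; then join it to 12 through the alkoxide/dithiane dianion. This moves the fragment union after the cyclization.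

2. **Step 12 (three-component thiomethylation on a base-sensitive α-ketol enone).** Fallback: build the side chain stepwise by Morita–Baylis–Hillman hydroxymethylation of 16 (imidazole, aq. CH2O), conversion to the primary allylic acetate or bromide, and displacement with 18. Alternatively, convert that allylic electrophile to the thiol (AcSK, then methanolysis) and open glycidate 17 with it.

3. **Step 7 (hindered, basic 2-alkyl dithiane anion adding to the enolizable β-silyloxy enone).** Enolization with loss of silanolate, or an eroded anti:syn ratio, would undermine C4′. Fallback: invert the linchpin order. Add parent 2-lithio-1,3-dithiane to 12 first, silylate the tertiary alcohol, then lithiate and alkylate with 2 and grow the chain by Steps 2–6 with the cyclopentenyl unit already attached.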